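**Numbering used throughout.** 1 2,4-dihydroxybenzaldehyde; 2 prenyl bromide; 3 diprenylated aldehyde; 4 its 4-O-silyl ether; 5 ring A acetal; 6 4-hydroxybenzaldehyde; 7 its 3-prenyl derivative; 8 silyl ether of 7; 9 methyl enol ether; 10 arylacetaldehyde; 11 ring B (E)-enol acetate; 12 oxocarbenium ion; 13 acetoxonium ion; 14 flavan from the key step; 15 flavan-4-ol; 16 silylated 3-acetoxyflavanone; 17 3-O-acetyl lespeflorin B3; 18 lespeflorin B3.

## Analysis of the target

Lespeflorin B3 (18) is a dihydroflavonol. Ring A is a benzene ring fused to ring C, a dihydropyranone made of O1, C2, C3, C4, C4a and C8a, and ring B is the aryl group on C2. Ring A carries prenyl groups at C6 and C8 on either side of the 7-hydroxyl and has only C5–H left; ring B carries a 4'-hydroxyl with a 3'-prenyl group. The two stereocentres, C2 (R) and C3 (R), are adjacent and trans, with the aryl and hydroxyl groups both equatorial. The trans relation is the thermodynamically preferred one, so the real task is the absolute configuration. The sensitive groups are the three trisubstituted prenyl alkenes (electrophilic oxidants, hydrogenation, strong acid next to a free ortho phenol) and the α-ketol of ring C. Under base the α-ketol can open at C2–O1 through the 4'-phenoxide, enolise at C3, rearrange, or autoxidise to the flavonol. The difficulty is to close ring C with both stereocentres on an electron-rich, fully substituted ring A without touching the prenyl groups. The strategy rests on one mapping: O1–C8a–C4a–C4 is the four-atom skeleton of an ortho-quinone methide of ring A (as its O-alkyl oxocarbenium ion), and C2–C3 is a styrene-type alkene of ring B that the para oxygen polarises so that C2 is the cationic and C3 the nucleophilic end.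

## Retrosynthetic reasoning

**18 ⇒ 17 ⇒ 16.** Only O–H bonds are made at the end. The silyl groups on O7 and O4' come off first and the C3 acetyl group last, under acid. No basic step is placed after the ketone exists, because the α-ketol with a free 4'-phenol is the base-sensitive part of the molecule.

**16 ⇒ 15 ⇒ 14.** The C4 carbonyl is traced back to a C4 hydroxyl and that to a C4 methoxy group. The C4–O bond of 14 is benzylic and is assisted by O1 (ortho) and O7 (para), so the exchange is an easy ionisation and the resulting alcohol is an activated benzylic alcohol for a mild oxidation. The C3 acetate is kept through both operations. It suppresses a pinacol-type hydride shift from C3 in the cation and leaves a single alcohol for the oxidant. The configuration at C4 is erased here.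

**14 ⇒ 5 + 11.** The cuts are C3–C4 and O1–C2, the two bonds of a hetero [4+2] annulation. They are placed there because each half is then a simple aldehyde derivative and because ring C, two skeletal bonds and all stereocentres come from one catalytic step. The four-atom partner is the acetal 5, which an acid ionises to an oxocarbenium ion; an acetal is used because the parent aldehyde is too weak an electrophile. The two-atom partner is the enol acetate 11. An acyl group on the enol oxygen is essential: acyloxy is a weaker donor than the 4-silyloxyphenyl group, so the oxygen-bearing carbon becomes the nucleophile and the product is a flavan, whereas an enol ether would react the other way round. The forward step has to control regiochemistry, the trans relation at C2/C3, the absolute configuration at C3, and chemoselectivity over three prenyl alkenes.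

**5 ⇒ 4 ⇒ 3 ⇒ 1 + 2.** The acetal comes from aldehyde 4, the silyl ether from the diphenol 3, and both prenyl groups from double C-alkylation of 1 with 2. The positions are dictated by the two oxygens of 1, and the hydrogen-bonded 2-hydroxyl stays free because it later becomes O1.

**11 ⇒ 10 ⇒ 9 ⇒ 8 ⇒ 7 ⇒ 6 + 2.** The enol acetate is the O-acylated enol of the arylacetaldehyde 10. Compound 10 is the one-carbon homologue of aldehyde 8, reached through the enol ether 9, and 8 is the silylated ortho-prenylation product 7 of 6 with 2. The silyl group keeps ring B a strong donor and prevents acid-induced cyclisation of the neighbouring prenyl group onto the phenol.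

## Alternatives that were turned down

**Alternative 1:** The cut is O1–C8a. Forward, the C2 alkoxide of the open-chain ketone A2 displaces fluoride at C8a ortho to the C4 carbonyl (intramolecular SNAr under a carbonate base in a dipolar aprotic solvent) and gives A1, the 3-O-allyl, 7,4'-bis-O-methoxymethyl derivative of the target.
- For: the ketone oxidation level and both stereocentres, set by an acyclic asymmetric aldol, are in place before ring closure; the closure needs no stereocontrol; only deprotections follow. On reliability of absolute stereocontrol it is stronger than the chosen route.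
- Against: C8a of A2 is flanked by the C8 prenyl group, and ring A is electron-rich. O7 is para to C4a and feeds electron density into the carbonyl that must stabilise the Meisenheimer intermediate, so forcing conditions are likely. Under those conditions the alkoxide of a β-hydroxy ketone can undergo retro-aldol cleavage of C2–C3, dehydration and epimerisation at C3. The fluorinated, diprenylated ring A piece is also longer to make than 5.
- Comparison: the chosen route closes ring C under acid at low temperature, where retro-aldol pathways do not exist, and needs no fluoroarene. It pays with an unprecedented key step and four steps afterwards.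

**Alternative 2:** Ring A is taken apart at C8–C8a and C5–C6. Forward, the lithium enolate of the symmetric ketone A5 adds to the methylthio-bearing carbon of the formyl dihydropyranone A4, thiolate leaves, and condensation with the formyl carbon followed by aromatisation gives A3 with the 7-hydroxyl free.
- For: both ring A prenyl groups arrive with a symmetric ketone, so no phenol prenylation is needed. On that point it is clearly stronger than the chosen route, whose step 1 is its weakest preparative step.
- Against: A4 must be made as a single enantiomer with C3 α to the ketone and C2–O1 part of a vinylogous thioester, and is then exposed to a lithium amide and an amidine base. Enolisation at C3 and opening at C2 threaten both stereocentres. The enolate carbon is a hindered secondary centre attacking a fully substituted alkene carbon, in competition with 1,2-addition to the formyl group. The sequence to A4 is long and linear.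
- Comparison: the chosen route sets the stereocentres late, under acid, from two aromatic aldehydes, and is convergent.

**Alternative 3:** The cut is C3–C4 alone. Forward, a chiral triazolium-derived carbene turns the ring A formyl group of the dialdehyde A7 into an acyl anion equivalent, which adds to the tethered aliphatic aldehyde and closes ring C as A6 while the C2 epimers of A7 interconvert.
- For: the C4 ketone and the C3 hydroxyl appear directly at the right oxidation level, so only acetal removal follows. In steps after the key step it is stronger than the chosen route.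
- Against: A7 is an α-aryl-α-aryloxy aldehyde, prone to enolisation, aldol reaction and oxidation, and its synthesis needs O-alkylation of a hindered phenol with a secondary benzylic electrophile. The carbene should prefer the aliphatic aldehyde over the electron-rich ring A aldehyde, which would give the isomeric ketol. The secondary α-ketol A6 can equilibrate under the basic carbene conditions. One catalyst must select both the C2 epimer and the aldehyde face to give the trans isomer.
- Comparison: in the chosen route the trans relation follows from the mechanism and the partners are stable, storable compounds. It pays with the C4 oxidation-state adjustment.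

Key step: step 9

**Remarks on the chemistry.**
- TBS = tert-butyldimethylsilyl; prenyl = 3-methylbut-2-en-1-yl; flavan numbering is used for 14–18.
- The sense of induction of the catalyst cannot be derived from first principles. The route is written for the catalyst enantiomer that gives the drawn configuration.
- 14 and 15 are drawn without configuration at C4. Their C3 descriptor is S and that of 16–18 is R, although the arrangement in space is the same; the change comes only from the ranking of C4 against C2.

## Route

Step 1
Reactants: 1 2,4-dihydroxybenzaldehyde; 2 prenyl bromide (1-bromo-3-methylbut-2-ene)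
Product: 3 2,4-dihydroxy-3,5-diprenylbenzaldehyde
Conditions: 2 (2.4 equiv), KOH (10% aq.), 0 °C → rt
Reagents that add atoms: none
Why: C-alkylation of the resorcinolate dianion in water, where hydrogen bonding shields the oxygens and the allylic bromide is taken up at C3 and C5, the only positions ortho or para to both oxygens; a modest yield is expected and mono-prenylated material can be resubmitted.

Step 2
Reactants: 3 2,4-dihydroxy-3,5-diprenylbenzaldehyde
Product: 4 4-[(tert-butyldimethylsilyl)oxy]-2-hydroxy-3,5-diprenylbenzaldehyde
Conditions: TBSCl (1.1 equiv), imidazole, DMF, 0 °C → rt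
Reagents that add atoms: tert-butyldimethylsilyl chloride, CC(C)(C)[Si](C)(C)Cl
Why: Silyl ether formation; the 2-hydroxyl is tied up in a hydrogen bond to the formyl group, so the more acidic 4-hydroxyl should react alone.

Step 3
Reactants: 4 4-[(tert-butyldimethylsilyl)oxy]-2-hydroxy-3,5-diprenylbenzaldehyde
Product: 5 2-(dimethoxymethyl)-5-[(tert-butyldimethylsilyl)oxy]-4,6-diprenylphenol
Conditions: HC(OMe)3, MeOH, TsOH·H2O (2 mol%), rt; Et3N, filtration through basic alumina
Reagents that add atoms: trimethyl orthoformate, COC(OC)OC; methanol, CO
Why: Acid-catalysed acetalisation driven by the orthoformate; quenching with base before concentration keeps the electron-rich ortho-hydroxy acetal from ionising, and the aryl silyl ether and prenyl groups tolerate the trace of acid.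

Step 4
Reactants: 6 4-hydroxybenzaldehyde; 2 prenyl bromide
Product: 7 4-hydroxy-3-prenylbenzaldehyde
Conditions: 2 (1.1 equiv), KOH (10% aq.), rt
Reagents that add atoms: none
Why: Ortho C-alkylation of the phenoxide in water; the O-prenyl ether by-product is separated.

Step 5
Reactants: 7 4-hydroxy-3-prenylbenzaldehyde
Product: 8 4-[(tert-butyldimethylsilyl)oxy]-3-prenylbenzaldehyde
Conditions: TBSCl, imidazole, DMF, rt
Reagents that add atoms: tert-butyldimethylsilyl chloride, CC(C)(C)[Si](C)(C)Cl
Why: Standard silylation of a phenol; the silyl ether keeps ring B a strong para donor and blocks cyclisation of the prenyl group onto oxygen in the later acid steps.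

Step 6
Reactants: 8 4-[(tert-butyldimethylsilyl)oxy]-3-prenylbenzaldehyde
Product: 9 tert-butyl[4-(2-methoxyvinyl)-2-prenylphenoxy]dimethylsilane (E/Z mixture)
Conditions: Ph3P(CH2OMe)Cl, NaN(SiMe3)2, THF, 0 °C → rt
Reagents that add atoms: (methoxymethyl)triphenylphosphonium chloride, COC[P+](c1ccccc1)(c1ccccc1)c1ccccc1.[Cl-]
Why: Wittig olefination with the methoxymethylene ylide, a one-carbon homologation; the alkene geometry is irrelevant, and the amide base is consumed by the salt before the aryl silyl ether is added.

Step 7
Reactants: 9 tert-butyl[4-(2-methoxyvinyl)-2-prenylphenoxy]dimethylsilane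
Product: 10 2-{4-[(tert-butyldimethylsilyl)oxy]-3-prenylphenyl}acetaldehyde
Conditions: HCO2H (88% aq.), CH2Cl2, rt; used crude
Reagents that add atoms: water, O
Why: Acid-catalysed enol ether hydrolysis (protonation at the benzylic carbon, addition of water, loss of methanol); formic acid is mild enough to spare the aryl silyl ether and the prenyl alkene.

Step 8
Reactants: 10 2-{4-[(tert-butyldimethylsilyl)oxy]-3-prenylphenyl}acetaldehyde
Product: 11 (E)-2-{4-[(tert-butyldimethylsilyl)oxy]-3-prenylphenyl}vinyl acetate
Conditions: Ac2O, Et3N, DMAP (cat.), CH2Cl2, rt; chromatography to isolate the E isomer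
Reagents that add atoms: acetic anhydride, CC(=O)OC(C)=O
Why: O-acylation of the easily formed, conjugated enolate of an arylacetaldehyde (enol ester formation); the E isomer is expected to predominate as the less hindered one, and the Z isomer is removed.

Step 9
Reactants: 5 2-(dimethoxymethyl)-5-[(tert-butyldimethylsilyl)oxy]-4,6-diprenylphenol; 11 (E)-2-{4-[(tert-butyldimethylsilyl)oxy]-3-prenylphenyl}vinyl acetate (1.5 equiv)
Product: 14 (2R,3S)-7-[(tert-butyldimethylsilyl)oxy]-2-{4-[(tert-butyldimethylsilyl)oxy]-3-prenylphenyl}-4-methoxy-6,8-diprenylchroman-3-yl acetate (2,3-trans; either C4 epimer), via oxocarbenium ion 12 (not isolated), via acetoxonium ion 13 (not isolated)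
Conditions: 3,3'-bis(2,4,6-triisopropylphenyl)-BINOL N-triflyl phosphoramide (10 mol%; the enantiomer that delivers (2R,3S)-14), 5 Å MS, toluene, −60 → −30 °C; Et3N
Reagents that add atoms: none
Why: Proposed new method: the phosphoramide protonates a methoxy group of 5 and the oxocarbenium ion 12 forms, held to the chiral anion by ion pairing and by a hydrogen bond from its ortho-hydroxyl; the acetoxy-bearing carbon of 11 (the future C3) attacks C4, since the 4-silyloxyphenyl group stabilises positive charge at C2 far better than an acyloxy group would at C3, and the acetate carbonyl captures that charge anti to the new bond as the trans-4,5-disubstituted acetoxonium ion 13. The closest known reaction type is the chiral Brønsted acid-catalysed [4+2] annulation of ortho-quinone methides and of salicylaldehyde acetals with styrenes and enol ethers; an enol ester as the two-carbon partner, which places oxygen on C3, has not been shown. Ring C closes when the phenol oxygen opens 13 at C2 with inversion (6-exo-tet) and returns its proton to the catalyst; anti capture followed by anti opening amounts to suprafacial addition across the E alkene, so the C2 aryl and C3 acetoxy groups should end trans, and a free benzylic cation would collapse to the same diequatorial isomer. C3 is set by the chiral anion in the C–C bond-forming event, C2 follows C3 through this relay, and C4 is set in the same event but is not needed. Because C4 is oxidised later, what counts is the face of the enol acetate: the two C3/C4 diastereomers that arise on one face of 12 have opposite configurations at C3 and C2 and would become enantiomers once C4 is a carbonyl, so one diastereomer has to dominate and the enantiomeric purity is read at 16. The step needs chemoselectivity for the donor-substituted styrenyl alkene over the three prenyl alkenes, which the para-silyloxy group and the bulk of the trisubstituted prenyl termini should provide, and regioselectivity for C3–C4 over C2–C4 bonding, which rests on aryl being the stronger donor. Low temperature and molecular sieves keep methanol from intercepting 13 and the acid from cyclising the ortho-prenyl phenol.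

Step 10
Reactants: 14 (2R,3S)-7-[(tert-butyldimethylsilyl)oxy]-2-{4-[(tert-butyldimethylsilyl)oxy]-3-prenylphenyl}-4-methoxy-6,8-diprenylchroman-3-yl acetate
Product: 15 (2R,3S)-7-[(tert-butyldimethylsilyl)oxy]-2-{4-[(tert-butyldimethylsilyl)oxy]-3-prenylphenyl}-4-hydroxy-6,8-diprenylchroman-3-yl acetate (either C4 epimer)
Conditions: TsOH·H2O (5 mol%), THF/H2O (4:1), 0 °C → rt; NaHCO3 as soon as 14 is consumed
Reagents that add atoms: water, O
Why: SN1 solvolysis of a benzylic ether whose cation is stabilised by O1 and O7; water captures the cation much faster than a proton is lost from C3, and the equatorial C3 acetate of the 2,3-trans series is badly placed to bridge to C4, so acyl migration should stay minor if the reaction is stopped early.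

Step 11
Reactants: 15 (2R,3S)-7-[(tert-butyldimethylsilyl)oxy]-2-{4-[(tert-butyldimethylsilyl)oxy]-3-prenylphenyl}-4-hydroxy-6,8-diprenylchroman-3-yl acetate
Product: 16 (2R,3R)-7-[(tert-butyldimethylsilyl)oxy]-2-{4-[(tert-butyldimethylsilyl)oxy]-3-prenylphenyl}-4-oxo-6,8-diprenylchroman-3-yl acetate
Conditions: MnO2 (activated, excess), CH2Cl2, rt
Reagents that add atoms: none
Why: Manganese dioxide oxidation of an electron-rich benzylic alcohol; both C4 epimers converge on one ketone, and the prenyl alkenes, silyl ethers and acetate are inert to this oxidant.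

Step 12
Reactants: 16 (2R,3R)-7-[(tert-butyldimethylsilyl)oxy]-2-{4-[(tert-butyldimethylsilyl)oxy]-3-prenylphenyl}-4-oxo-6,8-diprenylchroman-3-yl acetate
Product: 17 (2R,3R)-7-hydroxy-2-(4-hydroxy-3-prenylphenyl)-4-oxo-6,8-diprenylchroman-3-yl acetate
Conditions: Bu4NF, AcOH (1:1), THF, 0 °C
Reagents that add atoms: none
Why: Fluoride cleavage of aryl silyl ethers; the acetic acid buffer protonates the phenoxides at once, so the α-acetoxy ketone and the C2–O1 bond should not be exposed to base.

Step 13
Reactants: 17 (2R,3R)-7-hydroxy-2-(4-hydroxy-3-prenylphenyl)-4-oxo-6,8-diprenylchroman-3-yl acetate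
Product: 18 lespeflorin B3, (2R,3R)-3,7-dihydroxy-2-(4-hydroxy-3-prenylphenyl)-6,8-diprenylchroman-4-one
Conditions: HCl (0.5 M, from AcCl) in MeOH, 0 °C → rt
Reagents that add atoms: none
Why: Acid-catalysed transesterification (methanolysis) of the α-acetoxy ketone, the classical way from 3-acetoxyflavanones to dihydroflavonols; no base is used, so C2, C3 and the α-ketol should stay intact, and dilute methanolic acid at room temperature is the usual final operation on prenylated flavonoids.

## Compound list

1 | 2,4-dihydroxybenzaldehyde | O=Cc1ccc(O)cc1O | starting material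
2 | prenyl bromide (1-bromo-3-methylbut-2-ene) | CC(C)=CCBr | starting material
3 | 2,4-dihydroxy-3,5-diprenylbenzaldehyde | O=Cc1cc(CC=C(C)C)c(O)c(CC=C(C)C)c1O | intermediate
4 | 4-[(tert-butyldimethylsilyl)oxy]-2-hydroxy-3,5-diprenylbenzaldehyde | O=Cc1cc(CC=C(C)C)c(O[Si](C)(C)C(C)(C)C)c(CC=C(C)C)c1O | intermediate
5 | 2-(dimethoxymethyl)-5-[(tert-butyldimethylsilyl)oxy]-4,6-diprenylphenol | COC(OC)c1cc(CC=C(C)C)c(O[Si](C)(C)C(C)(C)C)c(CC=C(C)C)c1O | intermediate
6 | 4-hydroxybenzaldehyde | O=Cc1ccc(O)cc1 | starting material
7 | 4-hydroxy-3-prenylbenzaldehyde | CC(C)=CCc1cc(C=O)ccc1O | intermediate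
8 | 4-[(tert-butyldimethylsilyl)oxy]-3-prenylbenzaldehyde | CC(C)=CCc1cc(C=O)ccc1O[Si](C)(C)C(C)(C)C | intermediate
9 | tert-butyl[4-(2-methoxyvinyl)-2-prenylphenoxy]dimethylsilane (E/Z mixture) | COC=Cc1ccc(O[Si](C)(C)C(C)(C)C)c(CC=C(C)C)c1 | intermediate
10 | 2-{4-[(tert-butyldimethylsilyl)oxy]-3-prenylphenyl}acetaldehyde | O=CCc1ccc(O[Si](C)(C)C(C)(C)C)c(CC=C(C)C)c1 | intermediate
11 | (E)-2-{4-[(tert-butyldimethylsilyl)oxy]-3-prenylphenyl}vinyl acetate | CC(=O)O/C=C/c1ccc(O[Si](C)(C)C(C)(C)C)c(CC=C(C)C)c1 | intermediate
12 | O-methyl oxocarbenium ion of ring A (ion pair with the catalyst anion) | C[O+]=Cc1cc(CC=C(C)C)c(O[Si](C)(C)C(C)(C)C)c(CC=C(C)C)c1O | intermediate (not isolated)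
13 | trans-4,5-disubstituted 2-methyl-1,3-dioxolan-2-ylium (acetoxonium) ion, ring B aryl on one ring carbon and the ring A methoxymethine on the other | CC(C)=CCc1cc([C@@H]2O[C+](C)O[C@H]2C(OC)c3cc(CC=C(C)C)c(O[Si](C)(C)C(C)(C)C)c(CC=C(C)C)c3O)ccc1O[Si](C)(C)C(C)(C)C | intermediate (not isolated)
14 | (2R,3S)-7-[(tert-butyldimethylsilyl)oxy]-2-{4-[(tert-butyldimethylsilyl)oxy]-3-prenylphenyl}-4-methoxy-6,8-diprenylchroman-3-yl acetate (2,3-trans; either C4 epimer) | CC(C)=CCc1cc([C@H]2Oc3c(cc(CC=C(C)C)c(O[Si](C)(C)C(C)(C)C)c3CC=C(C)C)C(OC)[C@@H]2OC(C)=O)ccc1O[Si](C)(C)C(C)(C)C | intermediate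
15 | (2R,3S)-7-[(tert-butyldimethylsilyl)oxy]-2-{4-[(tert-butyldimethylsilyl)oxy]-3-prenylphenyl}-4-hydroxy-6,8-diprenylchroman-3-yl acetate (either C4 epimer) | CC(C)=CCc1cc([C@H]2Oc3c(cc(CC=C(C)C)c(O[Si](C)(C)C(C)(C)C)c3CC=C(C)C)C(O)[C@@H]2OC(C)=O)ccc1O[Si](C)(C)C(C)(C)C | intermediate
16 | (2R,3R)-7-[(tert-butyldimethylsilyl)oxy]-2-{4-[(tert-butyldimethylsilyl)oxy]-3-prenylphenyl}-4-oxo-6,8-diprenylchroman-3-yl acetate | CC(C)=CCc1cc([C@H]2Oc3c(cc(CC=C(C)C)c(O[Si](C)(C)C(C)(C)C)c3CC=C(C)C)C(=O)[C@@H]2OC(C)=O)ccc1O[Si](C)(C)C(C)(C)C | intermediate
17 | (2R,3R)-7-hydroxy-2-(4-hydroxy-3-prenylphenyl)-4-oxo-6,8-diprenylchroman-3-yl acetate | CC(C)=CCc1cc([C@H]2Oc3c(cc(CC=C(C)C)c(O)c3CC=C(C)C)C(=O)[C@@H]2OC(C)=O)ccc1O | intermediate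
18 | lespeflorin B3, (2R,3R)-3,7-dihydroxy-2-(4-hydroxy-3-prenylphenyl)-6,8-diprenylchroman-4-one | CC(C)=CCc1cc([C@H]2Oc3c(cc(CC=C(C)C)c(O)c3CC=C(C)C)C(=O)[C@@H]2O)ccc1O | target

## Step count and uncertain steps

Total: 13 steps. Longest linear sequence: 10 steps (steps 4–13, from 6 to 18).

**Step 9 (key step).** Several processes may go wrong.
- The oxocarbenium ion may be too weak an electrophile, since the para-silyloxy group stabilises it.
- The prenyl alkenes may compete as nucleophiles, or the acid may cyclise the ortho-prenyl phenol of 5.
- Methanol may capture the acetoxonium ion.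
- The enol acetate may transfer its acyl group to the free phenol of 5 under the acid.
- Facial selection on the enol acetate may be poor; this would not show in the C4 ratio but in the enantiomeric purity at 16.

The fallback is the chalcone epoxide route, all of it known chemistry. It sets out from 3 and 7 and comes back at 18. Aldehyde 3 is protected (MOMCl, NaH, DMF) to 2,4-bis(methoxymethoxy)-3,5-diprenylbenzaldehyde F1. MeMgBr gives 1-[2,4-bis(methoxymethoxy)-3,5-diprenylphenyl]ethanol F2, and oxidation (MnO2 or Dess–Martin periodinane) gives 1-[2,4-bis(methoxymethoxy)-3,5-diprenylphenyl]ethanone F3. Aldehyde 7 is protected (MOMCl, iPr2NEt) as 4-(methoxymethoxy)-3-prenylbenzaldehyde F4. Claisen–Schmidt condensation of F3 with F4 (KOH, EtOH) gives the (E)-chalcone F5. Julia–Colonna epoxidation (poly-L-leucine, urea–H2O2, DBU, THF) should give the (αR,βS)-epoxy ketone F6; nucleophilic epoxidation does not touch the prenyl alkenes. Methanolic HCl then removes the three acetal groups, and the freed 2'-phenol opens the epoxide at the benzylic carbon. C3 keeps the Cα–O bond of the epoxide and with it its configuration, C2 settles trans, and 18 results.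

**Step 10.** The C4 cation may lose the C3 proton to give a flav-3-ene enol acetate, or the acetate may bridge to C4 and migrate, and both drain material if the solvolysis runs too long. The fallback avoids the alcohol altogether. It sets out from 14 and comes back at 16: DDQ in wet CH2Cl2 abstracts hydride from C4–H of the benzylic methyl ether and water converts the methoxy-oxocarbenium ion into the ketone. It makes no new compound (F0). Its own risk is oxidation at the benzylic, allylic methylene groups of the prenyl chains.

**Step 13.** Acid may cyclise a prenyl group onto a free ortho phenol during a slow methanolysis, or the methanolysis may stall. The fallback removes the acetate before the ketone exists. It sets out from 14 and comes back at 18. iBu2AlH (CH2Cl2, −78 °C) cleaves the acetate to (2R,3S)-7-[(tert-butyldimethylsilyl)oxy]-2-{4-[(tert-butyldimethylsilyl)oxy]-3-prenylphenyl}-4-methoxy-6,8-diprenylchroman-3-ol F7. Solvolysis as in step 10 gives the 3,4-diol F8. MnO2 oxidises the benzylic hydroxyl selectively to (2R,3R)-7-[(tert-butyldimethylsilyl)oxy]-2-{4-[(tert-butyldimethylsilyl)oxy]-3-prenylphenyl}-3-hydroxy-6,8-diprenylchroman-4-one F9, and Bu4NF/AcOH gives 18. The price is an oxidation next to a free hydroxyl, where glycol cleavage has to be watched.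

**Step 1.** Poor control between C- and O-alkylation and between mono- and di-prenylation is likely, so the yield may be low. The fallback installs the groups one at a time by Claisen rearrangement. It sets out from 1 and comes back at 3. O-Alkylation of the 4-hydroxyl with methyl 2-methylbut-3-en-2-yl carbonate and Pd(PPh3)4 (zerovalent palladium, Tsuji–Trost reaction at the substituted terminus) gives 2-hydroxy-4-[(2-methylbut-3-en-2-yl)oxy]benzaldehyde F10. Heating (PhNEt2, 130 °C) gives 2,4-dihydroxy-3-prenylbenzaldehyde F11 by aromatic Claisen rearrangement; any 5-prenyl isomer converges in the next round. A second O-alkylation gives 2-hydroxy-4-[(2-methylbut-3-en-2-yl)oxy]-3-prenylbenzaldehyde F12, and a second Claisen rearrangement to the only free ortho position gives 3.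

**Step 8.** Control of alkene geometry may be poor, and the arylacetaldehyde may condense with itself under the basic acylation. A Z isomer would reach the 2,3-cis series if the acetoxonium relay is faster than bond rotation. The fallback fixes the geometry before the oxygen is introduced. It sets out from 8 and comes back at 11. A boron-Wittig reaction (CH2(Bpin)2, lithium 2,2,6,6-tetramethylpiperidide, THF, −78 °C → rt) gives the (E)-alkenyl pinacol boronate F13. Oxidative acetoxylation with Cu(OAc)2 (Chan–Lam type; DMAP, 4 Å MS, air, MeCN) should replace boron by acetate with retention of geometry.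

## Further compounds

F1 | step 9 | 2,4-bis(methoxymethoxy)-3,5-diprenylbenzaldehyde | O=Cc1cc(CC=C(C)C)c(OCOC)c(CC=C(C)C)c1OCOC
F2 | step 9 | 1-[2,4-bis(methoxymethoxy)-3,5-diprenylphenyl]ethanol (racemic) | CC(O)c1cc(CC=C(C)C)c(OCOC)c(CC=C(C)C)c1OCOC
F3 | step 9 | 1-[2,4-bis(methoxymethoxy)-3,5-diprenylphenyl]ethanone | CC(=O)c1cc(CC=C(C)C)c(OCOC)c(CC=C(C)C)c1OCOC
F4 | step 9 | 4-(methoxymethoxy)-3-prenylbenzaldehyde | COCOc1ccc(C=O)cc1CC=C(C)C
F5 | step 9 | (E)-1-[2,4-bis(methoxymethoxy)-3,5-diprenylphenyl]-3-[4-(methoxymethoxy)-3-prenylphenyl]prop-2-en-1-one | COCOc1ccc(/C=C/C(=O)c2cc(CC=C(C)C)c(OCOC)c(CC=C(C)C)c2OCOC)cc1CC=C(C)C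
F6 | step 9 | (2R,3S)-2,3-epoxy-1-[2,4-bis(methoxymethoxy)-3,5-diprenylphenyl]-3-[4-(methoxymethoxy)-3-prenylphenyl]propan-1-one | O=C([C@@H]1O[C@H]1c2ccc(OCOC)c(CC=C(C)C)c2)c3cc(CC=C(C)C)c(OCOC)c(CC=C(C)C)c3OCOC
F0 | step 10 | none | none
F7 | step 13 | (2R,3S)-7-[(tert-butyldimethylsilyl)oxy]-2-{4-[(tert-butyldimethylsilyl)oxy]-3-prenylphenyl}-4-methoxy-6,8-diprenylchroman-3-ol (either C4 epimer) | CC(C)=CCc1cc([C@H]2Oc3c(cc(CC=C(C)C)c(O[Si](C)(C)C(C)(C)C)c3CC=C(C)C)C(OC)[C@@H]2O)ccc1O[Si](C)(C)C(C)(C)C
F8 | step 13 | (2R,3S)-7-[(tert-butyldimethylsilyl)oxy]-2-{4-[(tert-butyldimethylsilyl)oxy]-3-prenylphenyl}-6,8-diprenylchromane-3,4-diol (either C4 epimer) | CC(C)=CCc1cc([C@H]2Oc3c(cc(CC=C(C)C)c(O[Si](C)(C)C(C)(C)C)c3CC=C(C)C)C(O)[C@@H]2O)ccc1O[Si](C)(C)C(C)(C)C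
F9 | step 13 | (2R,3R)-7-[(tert-butyldimethylsilyl)oxy]-2-{4-[(tert-butyldimethylsilyl)oxy]-3-prenylphenyl}-3-hydroxy-6,8-diprenylchroman-4-one | CC(C)=CCc1cc([C@H]2Oc3c(cc(CC=C(C)C)c(O[Si](C)(C)C(C)(C)C)c3CC=C(C)C)C(=O)[C@@H]2O)ccc1O[Si](C)(C)C(C)(C)C
F10 | step 1 | 2-hydroxy-4-[(2-methylbut-3-en-2-yl)oxy]benzaldehyde | O=Cc1ccc(OC(C)(C)C=C)cc1O
F11 | step 1 | 2,4-dihydroxy-3-prenylbenzaldehyde | O=Cc1ccc(O)c(CC=C(C)C)c1O
F12 | step 1 | 2-hydroxy-4-[(2-methylbut-3-en-2-yl)oxy]-3-prenylbenzaldehyde | O=Cc1ccc(OC(C)(C)C=C)c(CC=C(C)C)c1O
F13 | step 8 | (E)-tert-butyldimethyl{2-prenyl-4-[2-(4,4,5,5-tetramethyl-1,3,2-dioxaborolan-2-yl)vinyl]phenoxy}silane | CC(C)=CCc1cc(/C=C/B2OC(C)(C)C(C)(C)O2)ccc1O[Si](C)(C)C(C)(C)C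
A1 | alternative 1 | (2R,3R)-3-(allyloxy)-7-(methoxymethoxy)-2-[4-(methoxymethoxy)-3-prenylphenyl]-6,8-diprenylchroman-4-one | CC(C)=CCc1cc([C@H]2Oc3c(cc(CC=C(C)C)c(OCOC)c3CC=C(C)C)C(=O)[C@@H]2OCC=C)ccc1OCOC
A2 | alternative 1 | (2R,3R)-2-(allyloxy)-1-[2-fluoro-4-(methoxymethoxy)-3,5-diprenylphenyl]-3-hydroxy-3-[4-(methoxymethoxy)-3-prenylphenyl]propan-1-one | CC(C)=CCc1cc([C@@H](O)[C@@H](OCC=C)C(=O)c2cc(CC=C(C)C)c(OCOC)c(CC=C(C)C)c2F)ccc1OCOC
A3 | alternative 2 | (2R,3R)-3-[(tert-butyldimethylsilyl)oxy]-7-hydroxy-2-[4-(methoxymethoxy)-3-prenylphenyl]-6,8-diprenylchroman-4-one | CC(C)=CCc1cc([C@H]2Oc3c(cc(CC=C(C)C)c(O)c3CC=C(C)C)C(=O)[C@@H]2O[Si](C)(C)C(C)(C)C)ccc1OCOC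
A4 | alternative 2 | (2R,3R)-3-[(tert-butyldimethylsilyl)oxy]-2-[4-(methoxymethoxy)-3-prenylphenyl]-6-(methylthio)-4-oxo-3,4-dihydro-2H-pyran-5-carbaldehyde | CSC1=C(C=O)C(=O)[C@H](O[Si](C)(C)C(C)(C)C)[C@@H](c2ccc(OCOC)c(CC=C(C)C)c2)O1
A5 | alternative 2 | 2,10-dimethylundeca-2,9-dien-6-one | CC(C)=CCCC(=O)CCC=C(C)C
A6 | alternative 3 | (2R,3R)-3-hydroxy-7-(methoxymethoxy)-2-[4-(methoxymethoxy)-3-prenylphenyl]-6,8-diprenylchroman-4-one | CC(C)=CCc1cc([C@H]2Oc3c(cc(CC=C(C)C)c(OCOC)c3CC=C(C)C)C(=O)[C@@H]2O)ccc1OCOC
A7 | alternative 3 | 4-(methoxymethoxy)-2-{1-[4-(methoxymethoxy)-3-prenylphenyl]-2-oxoethoxy}-3,5-diprenylbenzaldehyde (racemic) | O=CC(Oc1c(CC=C(C)C)c(OCOC)c(CC=C(C)C)cc1C=O)c1ccc(OCOC)c(CC=C(C)C)c1
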